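**Assumption:** The target, 2'-hydroxy-3,7,8,4',5'-pentamethoxyflavone (C20H20O8), has no stereocentres, and its C2–C1' axis rotates freely. It is achiral, so "single enantiomer" does not apply and no stereocontrol is needed.

## Retrosynthetic overview
1. Both benzene rings are purchased. The B ring is 2-hydroxy-4,5-dimethoxybenzaldehyde (1), masked as its benzyl ether (2). The A ring is 2'-hydroxy-3',4'-dimethoxyacetophenone (3).
2. Disconnection 1 is the C2–C3 bond, made by Claisen–Schmidt condensation of 2 and 3 to give chalcone 4.
3. Disconnection 2 is O1–C2 plus C3–O, made by Algar–Flynn–Oyamada oxidative cyclisation to flavonol 5. The pyranone C ring is the only ring formed.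
4. The 3-OH is the only free OH in 5, so it is methylated cleanly to 6. Hydrogenolysis of the benzyl ether then releases the 2'-OH to give target 7.
5. The benzyl group is needed. Without it, the 3-OH and 2'-OH compete at the methylation step. Permethylation followed by Lewis-acid demethylation would cleave the carbonyl-chelated 3-OMe rather than the 2'-OMe.

## Route

**Step 1**
Reactants: 1, 2-hydroxy-4,5-dimethoxybenzaldehyde
Product: 2, 2-(benzyloxy)-4,5-dimethoxybenzaldehyde
Conditions: BnBr, K2CO3, DMF, 60 °C
Reagents that add atoms: benzyl bromide, BrCc1ccccc1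
Why: This is a Williamson ether synthesis. The single acidic phenol is deprotonated and alkylated by SN2, and the aldehyde and methyl ethers are inert.

**Step 2**
Reactants: 2, 2-(benzyloxy)-4,5-dimethoxybenzaldehyde; 3, 1-(2-hydroxy-3,4-dimethoxyphenyl)ethanone
Product: 4, (E)-3-[2-(benzyloxy)-4,5-dimethoxyphenyl]-1-(2-hydroxy-3,4-dimethoxyphenyl)prop-2-en-1-one
Conditions: 50% aq KOH, EtOH, rt, 48 h; then cold 2 M HCl
Reagents that add atoms: none (water is lost)
Why: This is a Claisen–Schmidt crossed aldol condensation. The aldehyde cannot enolise, so only the methyl ketone enolate adds, and E1cB dehydration gives the thermodynamic E-enone. That geometry is consumed in the next step.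

**Step 3**
Reactants: 4, the chalcone
Product: 5, 2-[2-(benzyloxy)-4,5-dimethoxyphenyl]-3-hydroxy-7,8-dimethoxy-4H-chromen-4-one
Conditions: 30% H2O2, 2 M aq NaOH, MeOH, 0 °C → rt; then HCl
Reagents that add atoms: hydrogen peroxide, OO (supplies the 3-oxygen)
Why: This is the Algar–Flynn–Oyamada reaction. Alkaline peroxide oxidises the enone, the 2'-phenoxide closes at the β-carbon (6-endo), and the resulting dihydroflavonol is oxidised in situ to the flavonol. Two features favour flavonol over aurone: the chalcone has no 6'-substituent, and the electron-rich B ring stabilises the β-position. The ethers survive these conditions.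

**Step 4**
Reactants: 5, the flavonol
Product: 6, 2-[2-(benzyloxy)-4,5-dimethoxyphenyl]-3,7,8-trimethoxy-4H-chromen-4-one
Conditions: MeI, K2CO3, acetone, reflux
Reagents that add atoms: iodomethane, CI
Why: This is a Williamson O-methylation. The 3-OH is the only acidic site, so no chemoselectivity problem arises.

**Step 5**
Reactants: 6, the benzyl-protected pentamethoxyflavone
Product: 7, 2-(2-hydroxy-4,5-dimethoxyphenyl)-3,7,8-trimethoxy-4H-chromen-4-one (target)
Conditions: H2 (1 atm), 10% Pd/C, EtOAc–MeOH, rt
Reagents that add atoms: none
Why: This is a catalytic hydrogenolysis of the benzylic C–O bond. The methyl ethers and the tetrasubstituted, vinylogous-ester C2=C3 bond are not reduced at 1 atm and room temperature.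

## Route check
- **Formula balance:** 1 C9H10O4 → 2 C16H16O4; 2 + 3 (C10H12O4) − H2O → 4 C26H26O7; + O − 2H → 5 C26H24O8; + CH2 → 6 C27H26O8; − C7H6 → 7 C20H20O8, which matches the target SMILES.
- **A-ring mapping:** Acetophenone C2-OH becomes O1, C3-OMe becomes 8-OMe and C4-OMe becomes 7-OMe.
- **B-ring mapping:** Aldehyde C2-O becomes the 2'-OH, and the 4,5-OMe groups become 4',5'-OMe.

## Compound list
| No. | Name | SMILES | Role |
|---|---|---|---|
| 1 | 2-hydroxy-4,5-dimethoxybenzaldehyde | COc1cc(O)c(C=O)cc1OC | starting material |
| 2 | 2-(benzyloxy)-4,5-dimethoxybenzaldehyde | COc1cc(OCc2ccccc2)c(C=O)cc1OC | intermediate |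
| 3 | 1-(2-hydroxy-3,4-dimethoxyphenyl)ethanone | CC(=O)c1ccc(OC)c(OC)c1O | starting material |
| 4 | (E)-2-benzyloxy-2'-hydroxy-3',4',4,5-tetramethoxychalcone | COc1ccc(C(=O)/C=C/c2cc(OC)c(OC)cc2OCc2ccccc2)c(O)c1OC | intermediate |
| 5 | 2'-benzyloxy-3-hydroxy-7,8,4',5'-tetramethoxyflavone | COc1cc(OCc2ccccc2)c(-c2oc3c(OC)c(OC)ccc3c(=O)c2O)cc1OC | intermediate |
| 6 | 2'-benzyloxy-3,7,8,4',5'-pentamethoxyflavone | COc1cc(OCc2ccccc2)c(-c2oc3c(OC)c(OC)ccc3c(=O)c2OC)cc1OC | intermediate |
| 7 | 2'-hydroxy-3,7,8,4',5'-pentamethoxyflavone | COc1cc(O)c(-c2oc3c(OC)c(OC)ccc3c(=O)c2OC)cc1OC | target |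

## Summary
**Total steps:** 5. **Longest linear sequence:** 5 (1 → 2 → 4 → 5 → 6 → 7).

I kept steps 2 and 3 separate rather than running them in one pot. Unreacted electron-rich aldehyde would be consumed by alkaline peroxide, and the chalcone crystallises easily.

**Three steps most likely to fail, each with a fallback:**
1. **Step 3 (AFO).** The ortho-OBn group may lower the yield, or the reaction may stop at the dihydroflavonol or give aurone. Fallback: cyclise chalcone 4 to the flavone with I2/DMSO. Then install the 3-OH by C2=C3 epoxidation with DMDO and ring opening, and rejoin the route at 5.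
2. **Step 2 (Claisen–Schmidt).** The aldehyde is very electron-rich and hindered, so conversion may be slow and incomplete. Fallback: switch to acylation chemistry. O-acylate 3 with 2-benzyloxy-4,5-dimethoxybenzoyl chloride, then carry out the Baker–Venkataraman rearrangement (KOH/pyridine) and acid cyclodehydration to the flavone, followed by C3 oxidation as above. Using the ω-methoxy analogue of 3 instead would deliver 6 directly.
3. **Step 5 (hydrogenolysis).** The hindered benzyl ether may cleave slowly, or the C2=C3 bond may be partly reduced. Fallback: change the protecting group at step 1 to MOM (MOMCl, iPr2NEt). MOM survives KOH, H2O2/NaOH and MeI/K2CO3, and is removed at the end with HCl/MeOH, which avoids reductive conditions.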